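Everything rests on cutting the γ-lactone (O1, C2 carbonyl, C3, C4, C5) into a two-carbon ketene, C2–C3, and a C4=C5 alkene. The feature exploited is that C5 is a bare OCH2 beside the one independent stereocentre, C4, which carries the CH2–ring B (3,4,5-trimethoxyphenyl) arm. A sulfinyl group can therefore sit on C5, steer events and later be erased. Dichloroketene is captured by the sulfinyl oxygen; a [3,3] shift forges C3–C4 and carboxylate collapse forges O1–C5, so ring and C4 configuration arise in one operation. The precursor is an enantiopure (R)-(Z)-alkenyl p-tolyl sulfoxide with sulfur and the ring B arm cis. Ring A enters last by trans-selective C3 alkylation.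

Key step: step 4

Assumption: ring A is the 3,4-dimethoxyphenyl group on the C3 arm, and the target is read as the (3R,4R)-trans lactone. CIP labels at sulfur and at C4 change along the route although the geometry does not; the reason is noted in the compound list.

Step 1
Reactants: 1 5-bromo-1,2,3-trimethoxybenzene; 2 methoxyallene (1-methoxypropa-1,2-diene)
Product: 4 1,2,3-trimethoxy-5-(prop-2-yn-1-yl)benzene, via 3,4,5-trimethoxyphenylmagnesium bromide 3 (not isolated)
Conditions: Mg, THF, 45 °C; then added to 2, CuBr (5 mol %), Et2O, 0 °C to rt; aq NH4Cl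
Reagents that add atoms: none
Why: Copper-catalysed SN2′ substitution of an allenyl ether by a Grignard reagent, in which the aryl group adds to the unsubstituted allene terminus and methoxide leaves, should give only the skipped terminal alkyne and avoid the arylallene that propargyl halides tend to deliver; no stereocentre is formed.

Step 2
Reactants: 4 1,2,3-trimethoxy-5-(prop-2-yn-1-yl)benzene; 5 (1R,2S,5R)-menthyl (S)-p-toluenesulfinate
Product: 7 (S)-1,2,3-trimethoxy-5-[3-(p-tolylsulfinyl)prop-2-yn-1-yl]benzene, via alkynylmagnesium bromide 6 (not isolated)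
Conditions: EtMgBr (1.0 equiv), THF, 0 °C to rt; then added to 5, toluene, −20 °C; cold aq NH4Cl
Reagents that add atoms: none
Why: In this Andersen sulfoxide synthesis the magnesium acetylide displaces menthoxide from sulfur with inversion, so the sulfur stereocentre of 7 is taken from 5, and inverse addition at low temperature keeps the acidic ArCH2 of the product away from excess base.

Step 3
Reactants: 7 (S)-1,2,3-trimethoxy-5-[3-(p-tolylsulfinyl)prop-2-yn-1-yl]benzene
Product: 8 (R)-(Z)-1-(p-tolylsulfinyl)-3-(3,4,5-trimethoxyphenyl)prop-1-ene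
Conditions: H2 (1 atm), RhCl(PPh3)3 (5 mol %), benzene, rt
Reagents that add atoms: none
Why: Homogeneous rhodium-catalysed syn-hydrogenation of a 1-alkynyl sulfoxide should stop at the cis-alkene because the hindered, electron-poor (Z)-alkenyl sulfoxide binds the metal poorly, while sulfur is untouched and the neutral medium leaves the benzylic allylic CH2 where it is.

Step 4
Reactants: 8 (R)-(Z)-1-(p-tolylsulfinyl)-3-(3,4,5-trimethoxyphenyl)prop-1-ene; 9 trichloroacetyl chloride
Product: 13 (4S,5R)-3,3-dichloro-4-(3,4,5-trimethoxybenzyl)-5-(p-tolylthio)dihydrofuran-2(3H)-one, via dichloroketene 10 (not isolated), via acyloxysulfonium enolate 11 (not isolated), via thionium carboxylate 12 (not isolated)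
Conditions: Zn–Cu couple, 9 (2–3 equiv, added slowly), THF, 0 °C
Reagents that add atoms: none
Why: Zinc strips two chlorines from 9 to give 10, whose central carbon is attacked by the sulfinyl oxygen of 8 to give zwitterion 11; its dichloroenolate carbon and C4 are the ends of a six-atom array, so a [3,3] shift makes C3–C4, breaks S–O and leaves 12, which closes O1–C5. The closest known reaction type is the γ-lactonisation of 1-alkenyl aryl sulfoxides by dichloroketene, a sulfonium-accelerated Claisen-type shift followed by Pummerer-type capture, which is established for (Z)-alkenyl p-tolyl sulfoxides. The single ring closes 5-exo-trig, the carboxylate oxygen attacking C5 while the C5=S+ π bond stays outside the new ring. C4 is controlled by the sulfur stereocentre: A(1,3) strain between the cis CH2–ring B arm and the p-tolyl group leaves only the rotamer in which the sulfur lone pair eclipses the alkene, this places the S–O bond over one face, and the suprafacial shift delivers C3 to that face, so (R)-sulfur should give (4S). C5 is controlled by the tether and the alkene geometry, because the carboxylate is released on the face where C3 has just bonded and closes before C4–C5 rotation, which should leave the arm and the thio group cis (5R), a centre that step 6 erases. The step needs facial selectivity at C4, secured by the Z geometry, and chemoselectivity for O-acylation and O-capture over [2+2] addition, deoxygenation by zinc and attack of ring B on the thionium carbon, secured by slow addition of 9, THF that ties up ZnCl2 and the proximity of the anionic carboxylate.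

Step 5
Reactants: 13 (4S,5R)-3,3-dichloro-4-(3,4,5-trimethoxybenzyl)-5-(p-tolylthio)dihydrofuran-2(3H)-one
Product: 14 (4R,5R)-4-(3,4,5-trimethoxybenzyl)-5-(p-tolylthio)dihydrofuran-2(3H)-one
Conditions: Zn dust, AcOH, rt to 50 °C
Reagents that add atoms: none
Why: Reductive dehalogenation of an α,α-dichloro carbonyl compound runs through zinc enolates that AcOH protonates, and C4 and C5 should stay untouched because no leaving group sits β to the carbonyl and the aryl ethers and the O,S-acetal tolerate the medium.

Step 6
Reactants: 14 (4R,5R)-4-(3,4,5-trimethoxybenzyl)-5-(p-tolylthio)dihydrofuran-2(3H)-one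
Product: 15 (R)-4-(3,4,5-trimethoxybenzyl)dihydrofuran-2(3H)-one
Conditions: Raney Ni (W-2, washed to neutrality), EtOH, rt to reflux
Reagents that add atoms: none
Why: Raney nickel reductive desulfurisation replaces the C5 thio group by hydrogen, which removes C5 as a stereocentre and leaves C4 alone, and the neutral catalyst keeps the O,S-acetal from opening to an aldehyde that could enolise at C4.

Step 7
Reactants: 15 (R)-4-(3,4,5-trimethoxybenzyl)dihydrofuran-2(3H)-one; 16 3,4-dimethoxybenzyl bromide
Product: 18 (3R,4R)-3-(3,4-dimethoxybenzyl)-4-(3,4,5-trimethoxybenzyl)dihydrofuran-2(3H)-one, via lithium enolate 17 (not isolated)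
Conditions: LiN(SiMe3)2 (1.05 equiv), THF, −78 °C; then 16, DMPU, −78 to −20 °C
Reagents that add atoms: none
Why: In this kinetic lithium enolate alkylation (SN2) of a β-substituted γ-butyrolactone the bromide approaches the planar enolate anti to the C4 arm, which should set C3 as R, trans to C4, and this is also the more stable isomer.

Compound list
1 | 5-bromo-1,2,3-trimethoxybenzene | COc1cc(Br)cc(OC)c1OC | starting material
2 | methoxyallene (1-methoxypropa-1,2-diene) | COC=C=C | starting material
3 | 3,4,5-trimethoxyphenylmagnesium bromide | COc1cc([Mg]Br)cc(OC)c1OC | intermediate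
4 | 1,2,3-trimethoxy-5-(prop-2-yn-1-yl)benzene | C#CCc1cc(OC)c(OC)c(OC)c1 | intermediate
5 | (1R,2S,5R)-menthyl (S)-p-toluenesulfinate | CC(C)[C@@H]1CC[C@@H](C)C[C@H]1O[S@](=O)c1ccc(C)cc1 | starting material
6 | 3-(3,4,5-trimethoxyphenyl)prop-1-ynylmagnesium bromide | Br[Mg]C#CCc1cc(OC)c(OC)c(OC)c1 | intermediate
7 | (S)-1,2,3-trimethoxy-5-[3-(p-tolylsulfinyl)prop-2-yn-1-yl]benzene (label S because the substituted alkynyl group outranks p-tolyl) | Cc1ccc(cc1)[S@](=O)C#CCc1cc(OC)c(OC)c(OC)c1 | intermediate
8 | (R)-(Z)-1-(p-tolylsulfinyl)-3-(3,4,5-trimethoxyphenyl)prop-1-ene (same geometry at sulfur as 7; p-tolyl now outranks the alkenyl group) | Cc1ccc(cc1)[S@](=O)/C=C\Cc1cc(OC)c(OC)c(OC)c1 | intermediate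
9 | trichloroacetyl chloride | ClC(Cl)(Cl)C(=O)Cl | starting material
10 | dichloroketene | ClC(Cl)=C=O | intermediate
11 | (R)-[(2,2-dichloro-1-oxidoethenyl)oxy](p-tolyl)[(Z)-3-(3,4,5-trimethoxyphenyl)prop-1-enyl]sulfonium, acyloxysulfonium enolate zwitterion | Cc1ccc(cc1)[S@+](OC([O-])=C(Cl)Cl)/C=C\Cc1cc(OC)c(OC)c(OC)c1 | intermediate
12 | (3S)-2,2-dichloro-4-(p-tolylsulfoniumylidene)-3-(3,4,5-trimethoxybenzyl)butanoate, thionium carboxylate zwitterion | [O-]C(=O)C(Cl)(Cl)[C@@H](Cc1cc(OC)c(OC)c(OC)c1)C=[S+]c1ccc(C)cc1 | intermediate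
13 | (4S,5R)-3,3-dichloro-4-(3,4,5-trimethoxybenzyl)-5-(p-tolylthio)dihydrofuran-2(3H)-one (4,5-cis; label 4S because CCl2 outranks C5) | O=C1O[C@H](Sc2ccc(C)cc2)[C@H](Cc3cc(OC)c(OC)c(OC)c3)C1(Cl)Cl | intermediate
14 | (4R,5R)-4-(3,4,5-trimethoxybenzyl)-5-(p-tolylthio)dihydrofuran-2(3H)-one (4,5-cis; same geometry as 13, C5 now outranks C3) | O=C1O[C@H](Sc2ccc(C)cc2)[C@H](Cc3cc(OC)c(OC)c(OC)c3)C1 | intermediate
15 | (R)-4-(3,4,5-trimethoxybenzyl)dihydrofuran-2(3H)-one | O=C1OC[C@H](Cc2cc(OC)c(OC)c(OC)c2)C1 | intermediate
16 | 3,4-dimethoxybenzyl bromide | COc1ccc(CBr)cc1OC | starting material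
17 | lithium (4R)-4-(3,4,5-trimethoxybenzyl)-4,5-dihydrofuran-2-olate | [Li+].[O-]C1=C[C@@H](Cc2cc(OC)c(OC)c(OC)c2)CO1 | intermediate
18 | (3R,4R)-3-(3,4-dimethoxybenzyl)-4-(3,4,5-trimethoxybenzyl)dihydrofuran-2(3H)-one | COc1ccc(C[C@H]2C(=O)OC[C@@H]2Cc2cc(OC)c(OC)c(OC)c2)cc1OC | target

Total step count: 7. Longest linear sequence: 7 steps (1 to 18); 2, 5, 9 and 16 are bought.

Steps most likely to fail

1. Step 4.
- What may go wrong: the sulfoxide may be deoxygenated by the zinc/acid chloride system before the ketene is captured. The alkene may drift out of conjugation with sulfur under ZnCl2. Reaction through the minor rotamer may erode facial selectivity at C4.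
- Fallback: chiral pool in place of chirality transfer. It sets out from 3, made from 1 as in step 1, and comes back at 15.
- (R)-Epichlorohydrin and diethyl malonate (NaOEt, EtOH, reflux) should give ethyl (1S,5R)-2-oxo-3-oxabicyclo[3.1.0]hexane-1-carboxylate F1. The sequence is epoxide opening, epoxide re-formation, 3-exo-tet cyclopropanation with inversion, then lactonisation.
- Grignard reagent 3 with CuI in THF at −30 °C should open this doubly activated cyclopropane at its CH2 (homoconjugate addition). No bond of the future C4 is touched. The product is ethyl (3S,4R)-2-oxo-4-(3,4,5-trimethoxybenzyl)tetrahydrofuran-3-carboxylate F2.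
- Krapcho dealkoxycarbonylation (LiCl, wet DMSO, 140 °C) then gives 15.

2. Step 2.
- What may go wrong: the product has a CH2 that is benzylic and propargylic to an acceptor alkyne, so base-induced propargyl-to-allenyl isomerisation may set in. Ligand exchange at sulfur by a second acetylide may lower the enantiopurity.
- Fallback: the C–S bond is made on an alkenyl instead of an alkynyl nucleophile. It sets out from 4 and comes back at 8, so 7 and the hydrogenation of step 3 are bypassed.
- NIS and AgNO3 (cat.) in acetone convert 4 into 5-(3-iodoprop-2-yn-1-yl)-1,2,3-trimethoxybenzene F3.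
- Diimide (2-nitrobenzenesulfonylhydrazide, Et3N, THF–iPrOH, rt) reduces it by syn addition to (Z)-5-(3-iodoprop-2-en-1-yl)-1,2,3-trimethoxybenzene F4.
- Iodine–magnesium exchange (iPrMgCl·LiCl, THF, −40 °C) with retention of geometry gives (Z)-3-(3,4,5-trimethoxyphenyl)prop-1-enylmagnesium chloride F5.
- F5 is added to 5 in toluene at −40 °C (Andersen synthesis, inversion at sulfur) and should give 8.

3. Step 7.
- What may go wrong: the electron-rich benzyl bromide may ionise and decompose before it is consumed. Proton exchange between enolate and product may lead to double alkylation and incomplete conversion.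
- Fallback: aldol addition and hydrogenolysis in place of SN2 alkylation. It sets out from 15 through enolate 17 and comes back at 18.
- Enolate 17 is trapped at −78 °C with 3,4-dimethoxybenzaldehyde, again anti to the C4 arm. This gives (3S,4R)-3-[(3,4-dimethoxyphenyl)(hydroxy)methyl]-4-(3,4,5-trimethoxybenzyl)dihydrofuran-2(3H)-one F6 (both carbinol epimers).
- Ac2O in pyridine at 0 °C gives the acetate (3S,4R)-3-[acetoxy(3,4-dimethoxyphenyl)methyl]-4-(3,4,5-trimethoxybenzyl)dihydrofuran-2(3H)-one F7.
- Neutral benzylic hydrogenolysis (H2, Pd/C, EtOAc) should give 18 without the acid that would drive a Friedel–Crafts closure onto ring B.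

Further compounds
F1 | step 4 | ethyl (1S,5R)-2-oxo-3-oxabicyclo[3.1.0]hexane-1-carboxylate | CCOC(=O)[C@]12C[C@H]1COC2=O
F2 | step 4 | ethyl (3S,4R)-2-oxo-4-(3,4,5-trimethoxybenzyl)tetrahydrofuran-3-carboxylate | CCOC(=O)[C@@H]1[C@@H](Cc2cc(OC)c(OC)c(OC)c2)COC1=O
F3 | step 2 | 5-(3-iodoprop-2-yn-1-yl)-1,2,3-trimethoxybenzene | IC#CCc1cc(OC)c(OC)c(OC)c1
F4 | step 2 | (Z)-5-(3-iodoprop-2-en-1-yl)-1,2,3-trimethoxybenzene | I/C=C\Cc1cc(OC)c(OC)c(OC)c1
F5 | step 2 | (Z)-3-(3,4,5-trimethoxyphenyl)prop-1-enylmagnesium chloride | Cl[Mg]/C=C\Cc1cc(OC)c(OC)c(OC)c1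
F6 | step 7 | (3S,4R)-3-[(3,4-dimethoxyphenyl)(hydroxy)methyl]-4-(3,4,5-trimethoxybenzyl)dihydrofuran-2(3H)-one, both carbinol epimers | COc1ccc(C(O)[C@H]2C(=O)OC[C@@H]2Cc2cc(OC)c(OC)c(OC)c2)cc1OC
F7 | step 7 | (3S,4R)-3-[acetoxy(3,4-dimethoxyphenyl)methyl]-4-(3,4,5-trimethoxybenzyl)dihydrofuran-2(3H)-one, both acetate epimers | COc1ccc(C(OC(C)=O)[C@H]2C(=O)OC[C@@H]2Cc2cc(OC)c(OC)c(OC)c2)cc1OC
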